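**Retrosynthetic overview**

1. Target 38 ⇐ bis-silyl ether 37 ⇐ lactol 36 ⇐ enal 34 (PMB removal, lactol closure) ⇐ aldehyde 32 (C13 by Mannich methylenation) ⇐ ester 30 ⇐ C9 alcohol 22 + acid 28 (from crotonaldehyde); 22 ⇐ ketone 21.
2. Feature: in the ten-membered carbocycle the atoms C9(O)–C8–C7–C6–C5=C4 form a cyclodec-5-enone unit, and the Z C1=C10 alkene next to C9 can be the alkene of a cyclohexene ring C9–C10–C1–C2–C3–C4. Hence 21 ⇐ anionic oxy-Cope ring expansion of the trans-1,2-dialkenylcyclohex-2-enol 18 (C6–C7 formed, C4–C9 broken; C6, C7 and the E C4=C5 alkene set together).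
3. 18 ⇐ ketone 13 + E-alkenyllithium 17 (from 4,4-diethoxybut-1-yne). 13 ⇐ 9 by turning the C4 propenyl group into the E-enol PMB ether (ozonolysis, CrCl2/Cl2CHB(pin) olefination, Cu(OAc)2 C–O coupling).
4. 9 ⇐ 2,6-dimethylphenol: quinone monoketal, reductive enol carbonate formation, palladium-catalysed decarboxylative asymmetric allylation (C4), CBS reduction (C2).
5. Ring order: six-membered carbocycle (from the arene) → ten-membered ring (step 13) → γ-lactone (steps 22 and 23).

Key step: step 13

Numbering: germacrane locants are used throughout, also for the six-membered precursors (ring atoms C9, C10, C1, C2, C3, C4; C14 on C10, C15 on C4; C11–C13 lactone carbons). Drawn with C1→C10 counterclockwise, the C2 oxygen, C11 on C7 and the C9 oxygen point up and the C6 oxygen points down (target 2R,6R,7S,9S; 1(10)Z,4E; side chain Z).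

Assumption: (S)-t-Bu-PHOX is taken to give the same facial sense with dienyl carbonate 4 as with the enol carbonate of 2-methylcyclohexanone; the antipodal ligand is used if the sense proves opposite.

Step 1
Reactants: 1 2,6-dimethylphenol
Product: 2 4,4-dimethoxy-2,6-dimethylcyclohexa-2,5-dien-1-one
Conditions: PhI(OAc)2 (2.2 equiv), MeOH, 0 °C to rt
Reagents that add atoms: methanol (CO), two molecules
Why: Hypervalent-iodine oxidative dearomatisation of a phenol whose ortho positions are blocked sends methanol twice to the free para carbon (by way of the 4-methoxyphenol), the standard access to para-quinone monoketals.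

Step 2
Reactants: 2 4,4-dimethoxy-2,6-dimethylcyclohexa-2,5-dien-1-one
Product: 4 allyl 4,4-dimethoxy-2,6-dimethylcyclohexa-1,5-dien-1-yl carbonate, via lithium dienolate 3 (not isolated)
Conditions: LiBH(s-Bu)3 (1.05 equiv), THF, −78 °C; then ClCO2CH2CH=CH2, −78 to 0 °C
Reagents that add atoms: allyl chloroformate (C=CCOC(Cl)=O)
Why: The bulky borohydride adds hydride 1,4 to the β-unsubstituted, α-methylated enone (carvone-type conjugate reduction; both enones of the symmetrical dienone give the same enolate, which cannot be reduced further), and the enolate is O-acylated by the chloroformate (reductive enolate trapping).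

Step 3
Reactants: 4 allyl 4,4-dimethoxy-2,6-dimethylcyclohexa-1,5-dien-1-yl carbonate
Product: 5 (R)-6-allyl-4,4-dimethoxy-2,6-dimethylcyclohex-2-en-1-one
Conditions: Pd2(dba)3 (2.5 mol %), (S)-t-Bu-PHOX (6 mol %), THF, 25 °C
Reagents that add atoms: none
Why: Tsuji–Trost decarboxylative asymmetric allylic alkylation, in which zerovalent palladium ionises the allyl carbonate, CO2 is lost and the allylpalladium enolate forms the C–C bond at the only available carbon (C4 of the cross-conjugated dienolate), the PHOX ligand choosing the enolate face and so setting the C4 quaternary centre.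

Step 4
Reactants: 5 (R)-6-allyl-4,4-dimethoxy-2,6-dimethylcyclohex-2-en-1-one
Product: 6 (S)-4,4-dimethoxy-2,6-dimethyl-6-[(E)-prop-1-enyl]cyclohex-2-en-1-one
Conditions: RuHCl(CO)(PPh3)3 (5 mol %), toluene, 80 °C
Reagents that add atoms: none
Why: Ruthenium hydride-catalysed alkene isomerisation (hydrometalation then β-hydride elimination) moves the terminal alkene one position inward and stops there because C4 is quaternary, and at this stage C2 carries no hydrogen, so the enone cannot migrate.

Step 5
Reactants: 6 (S)-4,4-dimethoxy-2,6-dimethyl-6-[(E)-prop-1-enyl]cyclohex-2-en-1-one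
Product: 7 (S)-3,5-dimethyl-5-[(E)-prop-1-enyl]cyclohex-2-ene-1,4-dione
Conditions: 1 M aq HCl, THF, 0 °C to rt
Reagents that add atoms: water (O)
Why: Acid-catalysed ketal hydrolysis unmasks the C2 ketone, while the quaternary C4 can neither epimerise nor allow aromatisation.

Step 6
Reactants: 7 (S)-3,5-dimethyl-5-[(E)-prop-1-enyl]cyclohex-2-ene-1,4-dione
Product: 8 (4R,6S)-4-hydroxy-2,6-dimethyl-6-[(E)-prop-1-enyl]cyclohex-2-en-1-one
Conditions: (S)-2-methyl-CBS-oxazaborolidine (0.2 equiv), catecholborane (1.2 equiv), toluene, −78 °C; MeOH quench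
Reagents that add atoms: none
Why: Corey–Bakshi–Shibata reduction, in which the oxazaborolidine binds the less hindered C2 carbonyl (CH2 and CH= neighbours, not the C9 carbonyl between a quaternary and a methyl-bearing carbon) with the alkenyl side as the large group, so that the (S)-catalyst should give the (R)-carbinol with the C2 hydroxyl cis to the C4 methyl under reagent control, the fixed s-trans enone excluding 1,4-reduction and any C2 epimer formed from the minor enantiomer of 7 being a separable diastereomer.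

Step 7
Reactants: 8 (4R,6S)-4-hydroxy-2,6-dimethyl-6-[(E)-prop-1-enyl]cyclohex-2-en-1-one
Product: 9 (4R,6S)-4-(tert-butyldimethylsilyloxy)-2,6-dimethyl-6-[(E)-prop-1-enyl]cyclohex-2-en-1-one
Conditions: TBSCl, imidazole, DMF, rt
Reagents that add atoms: tert-butyldimethylsilyl chloride (CC(C)(C)[Si](C)(C)Cl)
Why: Standard imidazole-promoted silylation of the secondary allylic alcohol gives an ether that withstands organolithium, KH and DDQ and leaves with fluoride at the end.

Step 8
Reactants: 9 (4R,6S)-4-(tert-butyldimethylsilyloxy)-2,6-dimethyl-6-[(E)-prop-1-enyl]cyclohex-2-en-1-one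
Product: 11 (1S,5R)-5-(tert-butyldimethylsilyloxy)-1,3-dimethyl-2-oxocyclohex-3-ene-1-carbaldehyde, via secondary ozonide 10 (not isolated)
Conditions: O3, CH2Cl2, −78 °C (Sudan Red 7B end point); then PPh3, −78 °C to rt
Reagents that add atoms: ozone ([O-][O+]=O)
Why: Ozonolysis with reductive work-up cleaves the electron-rich disubstituted propenyl alkene ahead of the electron-poor trisubstituted enone alkene and leaves the one-carbon aldehyde (C5) on C4; the non-enolisable keto aldehyde is used crude.

Step 9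
Reactants: 11 (1S,5R)-5-(tert-butyldimethylsilyloxy)-1,3-dimethyl-2-oxocyclohex-3-ene-1-carbaldehyde
Product: 12 (4R,6S)-4-(tert-butyldimethylsilyloxy)-2,6-dimethyl-6-[(E)-2-(4,4,5,5-tetramethyl-1,3,2-dioxaborolan-2-yl)ethenyl]cyclohex-2-en-1-one
Conditions: CrCl2 (8 equiv), Cl2CHB(pin) (2 equiv), LiI (4 equiv), THF, rt
Reagents that add atoms: 2-(dichloromethyl)-4,4,5,5-tetramethyl-1,3,2-dioxaborolane (ClC(Cl)B1OC(C)(C)C(C)(C)O1)
Why: Takai–Utimoto olefination, in which the geminal dichromium species adds to the aldehyde only (ketones are inert) and anti elimination from the β-oxido chromium intermediate gives the E-alkenylboronate, adding C6.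

Step 10
Reactants: 12 (4R,6S)-4-(tert-butyldimethylsilyloxy)-2,6-dimethyl-6-[(E)-2-(4,4,5,5-tetramethyl-1,3,2-dioxaborolan-2-yl)ethenyl]cyclohex-2-en-1-one
Product: 13 (4R,6S)-4-(tert-butyldimethylsilyloxy)-6-[(E)-2-(4-methoxybenzyloxy)ethenyl]-2,6-dimethylcyclohex-2-en-1-one
Conditions: Cu(OAc)2 (2 equiv), Et3N (4 equiv), 4-MeOC6H4CH2OH (20 equiv), 4 Å molecular sieves, CH2Cl2, air, rt
Reagents that add atoms: 4-methoxybenzyl alcohol (COc1ccc(CO)cc1)
Why: Chan–Lam–Evans-type oxidative C–O coupling of an alkenyl pinacol boronate with an alcohol, in which transmetalation to copper and reductive elimination proceed with retention, so the E-boronate becomes the E-enol ether at room temperature under conditions mild enough for the γ-silyloxy enone.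

Step 11
Reactants: 14 4,4-diethoxybut-1-yne
Product: 16 (E)-4,4-diethoxy-1-iodobut-1-ene, via alkenylzirconocene chloride 15 (not isolated)
Conditions: Cp2Zr(H)Cl (1.2 equiv), THF, rt; then I2, 0 °C
Reagents that add atoms: iodine (II)
Why: Hydrozirconation of the terminal alkyne is syn and places zirconium on the terminal carbon, and iodinolysis of the C–Zr bond occurs with retention, giving the E-iodoalkene.

Step 12
Reactants: 16 (E)-4,4-diethoxy-1-iodobut-1-ene; 13 (4R,6S)-4-(tert-butyldimethylsilyloxy)-6-[(E)-2-(4-methoxybenzyloxy)ethenyl]-2,6-dimethylcyclohex-2-en-1-one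
Product: 18 (1S,4R,6S)-4-(tert-butyldimethylsilyloxy)-1-[(E)-4,4-diethoxybut-1-enyl]-6-[(E)-2-(4-methoxybenzyloxy)ethenyl]-2,6-dimethylcyclohex-2-en-1-ol, via alkenyllithium 17 (not isolated)
Conditions: 16, t-BuLi (2.0 equiv), Et2O, −78 °C; then 13 in THF, −78 to −40 °C; aq NH4Cl
Reagents that add atoms: none
Why: Lithium–iodine exchange with retention gives the E-alkenyllithium, which adds 1,2 to the enone carbonyl; in the half-chair with the C2 silyloxy group pseudo-equatorial the C4 alkenyl arm is axial, so the nucleophile should enter axially on the opposite face (syn to the C4 methyl) and set C9 with the two alkenyl groups trans.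

Step 13
Reactants: 18 (1S,4R,6S)-4-(tert-butyldimethylsilyloxy)-1-[(E)-4,4-diethoxybut-1-enyl]-6-[(E)-2-(4-methoxybenzyloxy)ethenyl]-2,6-dimethylcyclohex-2-en-1-ol
Product: 21 (2Z,4R,6E,8S,9R)-4-(tert-butyldimethylsilyloxy)-9-(2,2-diethoxyethyl)-8-(4-methoxybenzyloxy)-2,6-dimethylcyclodeca-2,6-dien-1-one, via potassium alkoxide 19 (not isolated), via potassium enolate 20 (not isolated)
Conditions: KH (3 equiv), 18-crown-6 (3 equiv), THF, 0 °C to rt; then aq NH4Cl, −78 °C
Reagents that add atoms: none
Why: KH with 18-crown-6 turns the C9 hydroxyl into the unpaired potassium alkoxide 19, whose oxyanion weakens the C4–C9 bond so that the 1,5-diene C7=C8–C9–C4–C5=C6 undergoes a concerted [3,3] shift, forming C6–C7 and the C4=C5 alkene and giving the C8=C9 enolate 20, which is protonated at C8 on cold quench. The closest known reaction type is the anion-accelerated oxy-Cope rearrangement of trans-6-alkenyl-1-vinylcyclohex-2-enols to (Z,E)-cyclodeca-2,6-dienones. The ten-membered ring is closed by a four-atom ring expansion of the six-membered ring through a six-centre chair transition state (C6–C7 made while C4–C9 is broken), not by an end-to-end cyclisation. C6 and C7 are fixed together by that chair: both migrating alkenes are E, so the C6 oxygen and C11 sit equatorial and emerge anti (the later trans lactone), and their absolute sense is relayed from C4 and C9 because the two alkenyl groups are trans and both equatorial while the oxide and the C15 methyl are axial; the equatorial C3 gives the E C4=C5 alkene and the ring alkene is carried over as the Z C1=C10 enone. The step needs the chair through the exocyclic C7=C8 arm to beat the boat that would engage the ring C10=C1 alkene, which is secured because that boat would require the C4 arm to fold axially across the ring; the reactive chair carries a 1,3-diaxial contact between the C15 methyl and the C2 silyloxy group, so warming to room temperature may be required. The enol ether, the acetal and the silyl ether are inert to the alkoxide, and the enolate has no β-leaving group.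

Step 14
Reactants: 21 (2Z,4R,6E,8S,9R)-4-(tert-butyldimethylsilyloxy)-9-(2,2-diethoxyethyl)-8-(4-methoxybenzyloxy)-2,6-dimethylcyclodeca-2,6-dien-1-one
Product: 22 (1S,2Z,4R,6E,8S,9S)-4-(tert-butyldimethylsilyloxy)-9-(2,2-diethoxyethyl)-8-(4-methoxybenzyloxy)-2,6-dimethylcyclodeca-2,6-dien-1-ol
Conditions: (R)-2-methyl-CBS-oxazaborolidine (1.0 equiv), catecholborane (1.5 equiv), toluene/CH2Cl2, −78 to −40 °C; MeOH quench
Reagents that add atoms: none
Why: Corey–Bakshi–Shibata reduction of the α-methyl enone carbonyl with the C10 alkenyl carbon as the large group, so that the (R)-catalyst should deliver hydride to the face giving the (9S)-allylic alcohol (C9 oxygen on the face of C11) by reagent control over the conformational bias of the ten-membered ring, catalysed 1,2-delivery at −78 °C outrunning conjugate reduction.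

Step 15
Reactants: 23 (E)-but-2-enal (crotonaldehyde)
Product: 24 (Z)-2-iodobut-2-enal
Conditions: I2 (1.5 equiv), K2CO3, DMAP (0.2 equiv), THF/H2O 1:1, rt
Reagents that add atoms: iodine (II)
Why: α-Iodination of the enal by conjugate addition of DMAP, iodination of the enolate and E1cB loss of DMAP places iodine on C2 with the methyl group cis to iodine and trans to the formyl group, as in the starting E-enal.

Step 16
Reactants: 24 (Z)-2-iodobut-2-enal
Product: 25 (Z)-2-iodobut-2-en-1-ol
Conditions: NaBH4, MeOH, 0 °C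
Reagents that add atoms: none
Why: 1,2-Reduction of the aldehyde by borohydride at 0 °C leaves the vinyl iodide and the alkene geometry untouched.

Step 17
Reactants: 25 (Z)-2-iodobut-2-en-1-ol
Product: 26 (Z)-tert-butyl[(2-iodobut-2-enyl)oxy]dimethylsilane
Conditions: TBSCl, imidazole, CH2Cl2, rt
Reagents that add atoms: tert-butyldimethylsilyl chloride (CC(C)(C)[Si](C)(C)Cl)
Why: Standard silylation of the primary allylic alcohol, chosen so that both silyl ethers leave together in the last step.

Step 18
Reactants: 26 (Z)-tert-butyl[(2-iodobut-2-enyl)oxy]dimethylsilane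
Product: 28 (Z)-2-[(tert-butyldimethylsilyloxy)methyl]but-2-enoic acid, via alkenyllithium 27 (not isolated)
Conditions: t-BuLi (2.1 equiv), Et2O, −78 °C; then CO2 (gas), −78 °C; 0.5 M aq HCl to pH 3, 0 °C
Reagents that add atoms: carbon dioxide (O=C=O)
Why: Lithium–iodine exchange and carboxylation of the alkenyllithium both proceed with retention, so the carboxyl group ends cis to the β-methyl group (angelate-type Z acid), ether solvent, −78 °C and immediate CO2 quench suppressing O-to-C silyl migration.

Step 19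
Reactants: 28 (Z)-2-[(tert-butyldimethylsilyloxy)methyl]but-2-enoic acid; 22 (1S,2Z,4R,6E,8S,9S)-4-(tert-butyldimethylsilyloxy)-9-(2,2-diethoxyethyl)-8-(4-methoxybenzyloxy)-2,6-dimethylcyclodeca-2,6-dien-1-ol
Product: 30 9-O-{(Z)-2-[(tert-butyldimethylsilyloxy)methyl]but-2-enoyl} ester of alcohol 22 (C9 configuration retained), via mixed anhydride 29 (not isolated)
Conditions: 28, 2,4,6-Cl3C6H2COCl, Et3N, toluene, rt; then 22, DMAP, toluene, rt
Reagents that add atoms: none
Why: Yamaguchi esterification through the mixed 2,4,6-trichlorobenzoic anhydride and DMAP acylates the hindered secondary allylic C9 alcohol with retention at C9 and is the usual choice for angelate-type acids because the Z alkene is not isomerised.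

Step 20
Reactants: 30 9-O-{(Z)-2-[(tert-butyldimethylsilyloxy)methyl]but-2-enoyl} ester of alcohol 22
Product: 32 C12 aldehyde (30 in which CH(OEt)2 has become CHO), via collidinium adduct 31 (not isolated)
Conditions: Et3SiOTf (2 equiv), 2,4,6-collidine (3 equiv), CH2Cl2, 0 °C; then H2O, rt
Reagents that add atoms: water (O)
Why: Chemoselective acetal cleavage by the silyl triflate/collidine method, in which the acyclic acetal is ionised and trapped as a collidinium adduct that water hydrolyses to the aldehyde under buffered conditions that spare both silyl ethers, the allylic PMB ether, the ester and the acid-sensitive 1(10),4-diene.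

Step 21
Reactants: 32 C12 aldehyde (30 in which CH(OEt)2 has become CHO)
Product: 34 C11-methylene C12 aldehyde (32 with C11=C13H2), via Mannich base 33 (not isolated)
Conditions: Me2N=CH2 I (3 equiv), Et3N (5 equiv), CH2Cl2, rt
Reagents that add atoms: N,N-dimethylmethyleneiminium iodide (C=[N+](C)C.[I-])
Why: Mannich reaction of the enolisable aldehyde with the iminium salt followed by E1cB loss of dimethylamine (aldehyde α-methylenation with Eschenmoser's salt) introduces C13 without strong base, the side-chain ester having no α-hydrogen.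

Step 22
Reactants: 34 C11-methylene C12 aldehyde (32 with C11=C13H2)
Product: 36 12,6-lactol (trans-fused at C6/C7; both C12 anomers), via hydroxy enal 35 (not isolated)
Conditions: DDQ (1.3 equiv), CH2Cl2/pH 7 phosphate buffer 10:1, 0 °C
Reagents that add atoms: none
Why: DDQ oxidises the electron-rich PMB ether to an oxocarbenium ion that water cleaves, and the freed C6 hydroxyl adds 5-exo to the C12 aldehyde to give the α-methylene lactol without touching C6 or C7.

Step 23
Reactants: 36 12,6-lactol (trans-fused at C6/C7; both C12 anomers)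
Product: 37 2-O-TBS and side-chain O-TBS ether of the target (α-methylene lactone)
Conditions: MnO2 (20 equiv), CH2Cl2, rt
Reagents that add atoms: none
Why: MnO2 oxidation of the allylic lactol gives the α-methylene-γ-butyrolactone under neutral conditions, no other free hydroxyl being present.

Step 24
Reactants: 37 2-O-TBS and side-chain O-TBS ether of the target (α-methylene lactone)
Product: 38 CNP0273961.1 (target)
Conditions: HF·pyridine, pyridine, THF, 0 °C to rt
Reagents that add atoms: none
Why: Pyridine-buffered HF·pyridine cleaves both silyl ethers while avoiding basic fluoride (conjugate addition to the α-methylene lactone, acyl migration) and strong acid (transannular cyclisation of the 1(10),4-diene).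

**Compound list**

1 | 2,6-dimethylphenol | Cc1cccc(C)c1O | starting material
2 | 4,4-dimethoxy-2,6-dimethylcyclohexa-2,5-dien-1-one | CC1=CC(OC)(OC)C=C(C)C1=O | intermediate
3 | lithium 4,4-dimethoxy-2,6-dimethylcyclohexa-1,5-dien-1-olate (not isolated) | [Li+].[O-]C1=C(C)CC(OC)(OC)C=C1C | intermediate
4 | allyl 4,4-dimethoxy-2,6-dimethylcyclohexa-1,5-dien-1-yl carbonate | C=CCOC(=O)OC1=C(C)CC(OC)(OC)C=C1C | intermediate
5 | (R)-6-allyl-4,4-dimethoxy-2,6-dimethylcyclohex-2-en-1-one | O=C1C(C)=CC(OC)(OC)C[C@@]1(C)CC=C | intermediate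
6 | (S)-4,4-dimethoxy-2,6-dimethyl-6-[(E)-prop-1-enyl]cyclohex-2-en-1-one | O=C1C(C)=CC(OC)(OC)C[C@@]1(C)/C=C/C | intermediate
7 | (S)-3,5-dimethyl-5-[(E)-prop-1-enyl]cyclohex-2-ene-1,4-dione | O=C1C(C)=CC(=O)C[C@@]1(C)/C=C/C | intermediate
8 | (4R,6S)-4-hydroxy-2,6-dimethyl-6-[(E)-prop-1-enyl]cyclohex-2-en-1-one | O=C1C(C)=C[C@H](O)C[C@@]1(C)/C=C/C | intermediate
9 | (4R,6S)-4-(tert-butyldimethylsilyloxy)-2,6-dimethyl-6-[(E)-prop-1-enyl]cyclohex-2-en-1-one | O=C1C(C)=C[C@H](O[Si](C)(C)C(C)(C)C)C[C@@]1(C)/C=C/C | intermediate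
10 | secondary ozonide of 9: (4R,6S)-4-(tert-butyldimethylsilyloxy)-2,6-dimethyl-6-(5-methyl-1,2,4-trioxolan-3-yl)cyclohex-2-en-1-one, ozonide diastereomers (not isolated) | O=C1C(C)=C[C@H](O[Si](C)(C)C(C)(C)C)C[C@@]1(C)C2OOC(C)O2 | intermediate
11 | (1S,5R)-5-(tert-butyldimethylsilyloxy)-1,3-dimethyl-2-oxocyclohex-3-ene-1-carbaldehyde | O=C1C(C)=C[C@H](O[Si](C)(C)C(C)(C)C)C[C@@]1(C)C=O | intermediate
12 | (4R,6S)-4-(tert-butyldimethylsilyloxy)-2,6-dimethyl-6-[(E)-2-(4,4,5,5-tetramethyl-1,3,2-dioxaborolan-2-yl)ethenyl]cyclohex-2-en-1-one | O=C1C(C)=C[C@H](O[Si](C)(C)C(C)(C)C)C[C@@]1(C)/C=C/B2OC(C)(C)C(C)(C)O2 | intermediate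
13 | (4R,6S)-4-(tert-butyldimethylsilyloxy)-6-[(E)-2-(4-methoxybenzyloxy)ethenyl]-2,6-dimethylcyclohex-2-en-1-one | O=C1C(C)=C[C@H](O[Si](C)(C)C(C)(C)C)C[C@@]1(C)/C=C/OCc2ccc(OC)cc2 | intermediate
14 | 4,4-diethoxybut-1-yne | C#CCC(OCC)OCC | starting material
15 | (E)-(4,4-diethoxybut-1-enyl)zirconocene chloride (not isolated) | CCOC(OCC)C/C=C/[Zr](Cl)(C1C=CC=C1)C1C=CC=C1 | intermediate
16 | (E)-4,4-diethoxy-1-iodobut-1-ene | CCOC(OCC)C/C=C/I | intermediate
17 | (E)-(4,4-diethoxybut-1-enyl)lithium (not isolated) | CCOC(OCC)C/C=C/[Li] | intermediate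
18 | (1S,4R,6S)-4-(tert-butyldimethylsilyloxy)-1-[(E)-4,4-diethoxybut-1-enyl]-6-[(E)-2-(4-methoxybenzyloxy)ethenyl]-2,6-dimethylcyclohex-2-en-1-ol (oxy-Cope precursor; alkenyl groups trans) | O[C@@]1(/C=C/CC(OCC)OCC)C(C)=C[C@H](O[Si](C)(C)C(C)(C)C)C[C@@]1(C)/C=C/OCc2ccc(OC)cc2 | intermediate
19 | potassium alkoxide of 18 (not isolated) | [K+].[O-][C@@]1(/C=C/CC(OCC)OCC)C(C)=C[C@H](O[Si](C)(C)C(C)(C)C)C[C@@]1(C)/C=C/OCc2ccc(OC)cc2 | intermediate
20 | potassium C8=C9 enolate of 21, C7 and C10 trans across the enolate bond (not isolated) | [K+].[C@@H]1(OCc2ccc(OC)cc2)/C=C(\C)C[C@@H](O[Si](C)(C)C(C)(C)C)/C=C(/C)\C([O-])=C\[C@H]1CC(OCC)OCC | intermediate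
21 | (2Z,4R,6E,8S,9R)-4-(tert-butyldimethylsilyloxy)-9-(2,2-diethoxyethyl)-8-(4-methoxybenzyloxy)-2,6-dimethylcyclodeca-2,6-dien-1-one (oxy-Cope product) | [C@@H]1(OCc2ccc(OC)cc2)/C=C(\C)C[C@@H](O[Si](C)(C)C(C)(C)C)/C=C(/C)C(=O)C[C@H]1CC(OCC)OCC | intermediate
22 | (1S,2Z,4R,6E,8S,9S)-4-(tert-butyldimethylsilyloxy)-9-(2,2-diethoxyethyl)-8-(4-methoxybenzyloxy)-2,6-dimethylcyclodeca-2,6-dien-1-ol | [C@@H]1(OCc2ccc(OC)cc2)/C=C(\C)C[C@@H](O[Si](C)(C)C(C)(C)C)/C=C(/C)[C@@H](O)C[C@H]1CC(OCC)OCC | intermediate
23 | (E)-but-2-enal (crotonaldehyde) | C/C=C/C=O | starting material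
24 | (Z)-2-iodobut-2-enal | C/C=C(\I)C=O | intermediate
25 | (Z)-2-iodobut-2-en-1-ol | C/C=C(\I)CO | intermediate
26 | (Z)-tert-butyl[(2-iodobut-2-enyl)oxy]dimethylsilane | C/C=C(\I)CO[Si](C)(C)C(C)(C)C | intermediate
27 | (E)-{1-[(tert-butyldimethylsilyloxy)methyl]prop-1-enyl}lithium, lithium cis to methyl (not isolated) | C/C=C(\[Li])CO[Si](C)(C)C(C)(C)C | intermediate
28 | (Z)-2-[(tert-butyldimethylsilyloxy)methyl]but-2-enoic acid | C/C=C(/CO[Si](C)(C)C(C)(C)C)C(=O)O | intermediate
29 | mixed anhydride of 28 with 2,4,6-trichlorobenzoic acid (not isolated) | C/C=C(/CO[Si](C)(C)C(C)(C)C)C(=O)OC(=O)c1c(Cl)cc(Cl)cc1Cl | intermediate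
30 | 9-O-{(Z)-2-[(tert-butyldimethylsilyloxy)methyl]but-2-enoyl} ester of 22 | [C@@H]1(OCc2ccc(OC)cc2)/C=C(\C)C[C@@H](O[Si](C)(C)C(C)(C)C)/C=C(/C)[C@@H](OC(=O)/C(=C\C)CO[Si](C)(C)C(C)(C)C)C[C@H]1CC(OCC)OCC | intermediate
31 | collidinium adduct: 30 with one C12 ethoxy group replaced by N-bound 2,4,6-trimethylpyridinium, triflate salt (not isolated) | [C@@H]1(OCc2ccc(OC)cc2)/C=C(\C)C[C@@H](O[Si](C)(C)C(C)(C)C)/C=C(/C)[C@@H](OC(=O)/C(=C\C)CO[Si](C)(C)C(C)(C)C)C[C@H]1CC(OCC)[n+]3c(C)cc(C)cc3C.[O-]S(=O)(=O)C(F)(F)F | intermediate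
32 | C12 aldehyde (30 with CH(OEt)2 replaced by CHO) | [C@@H]1(OCc2ccc(OC)cc2)/C=C(\C)C[C@@H](O[Si](C)(C)C(C)(C)C)/C=C(/C)[C@@H](OC(=O)/C(=C\C)CO[Si](C)(C)C(C)(C)C)C[C@H]1CC=O | intermediate
33 | Mannich base: 32 bearing CH2NMe2 on C11, both C11 epimers (not isolated) | [C@@H]1(OCc2ccc(OC)cc2)/C=C(\C)C[C@@H](O[Si](C)(C)C(C)(C)C)/C=C(/C)[C@@H](OC(=O)/C(=C\C)CO[Si](C)(C)C(C)(C)C)C[C@H]1C(CN(C)C)C=O | intermediate
34 | C11-methylene C12 aldehyde (2-substituted acrolein on C7) | [C@@H]1(OCc2ccc(OC)cc2)/C=C(\C)C[C@@H](O[Si](C)(C)C(C)(C)C)/C=C(/C)[C@@H](OC(=O)/C(=C\C)CO[Si](C)(C)C(C)(C)C)C[C@H]1C(=C)C=O | intermediate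
35 | 6-hydroxy enal (34 without the PMB group; not isolated) | [C@@H]1(O)/C=C(\C)C[C@@H](O[Si](C)(C)C(C)(C)C)/C=C(/C)[C@@H](OC(=O)/C(=C\C)CO[Si](C)(C)C(C)(C)C)C[C@H]1C(=C)C=O | intermediate
36 | 12,6-lactol of 35, trans-fused, both C12 anomers | C=C1C(O)O[C@@H]2/C=C(\C)C[C@@H](O[Si](C)(C)C(C)(C)C)/C=C(/C)[C@@H](OC(=O)/C(=C\C)CO[Si](C)(C)C(C)(C)C)C[C@@H]12 | intermediate
37 | 2-O-TBS, side-chain O-TBS ether of the target | C=C1C(=O)O[C@@H]2/C=C(\C)C[C@@H](O[Si](C)(C)C(C)(C)C)/C=C(/C)[C@@H](OC(=O)/C(=C\C)CO[Si](C)(C)C(C)(C)C)C[C@@H]12 | intermediate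
38 | CNP0273961.1: (2R,6R,7S,9S,1(10)Z,4E)-2-hydroxy-9-[(Z)-2-(hydroxymethyl)but-2-enoyloxy]germacra-1(10),4,11(13)-trien-12,6-olide | C=C1C(=O)O[C@@H]2/C=C(\C)C[C@@H](O)/C=C(/C)[C@@H](OC(=O)/C(=C\C)CO)C[C@@H]12 | target

**Step count**

Total: 24 steps. Longest linear sequence: 19 steps (steps 1–10, 12–14, 19–24); side sequences are step 11 (alkenyl iodide) and steps 15–18 (side-chain acid).

**Steps most likely to fail, with fallbacks**

Step 13 (ring expansion). The unpaired alkoxide may decompose by base-mediated pathways (β-fragmentation, deprotonation next to the enol ether) faster than a rearrangement slowed by the strained reactive conformer. The fallback is the neutral thermal variant and sets out from 18. Silylation with N-(trimethylsilyl)imidazole in CH2Cl2 gives the C9 trimethylsilyl ether F1. Heating F1 in degassed toluene at 180–200 °C in a base-washed sealed tube drives the siloxy-Cope rearrangement through the same chair to the trimethylsilyl dienol ether F2. K2CO3 in MeOH at 0 °C then cleaves the enol silyl ether and the route is rejoined at 21.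

Step 14 (C9 reduction). Hydride delivery to the conformationally mobile ten-membered enone may show poor or reversed facial selectivity if the ring conformation overrides the catalyst. The fallback sets out from 21. Reduction under substrate control (NaBH4/CeCl3, MeOH, −78 °C) or with the antipodal catalyst gives the C9 epimer, the (9R)-alcohol F3. F3 is esterified with acid 28 under Mitsunobu conditions (PPh3, DIAD, toluene, 0 °C), which inverts C9 and gives ester 30 directly, where the route is rejoined. Any F3 separated from 22 in the main route is funnelled into 30 in the same way.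

Step 12 (carbonyl addition). Attack of the bulky sp2 nucleophile on the hindered enone may occur with poor facial selectivity (entry syn to the C4 arm) or be diverted to electron transfer and enolisation. The fallback sets out from 13 and uses a slimmer nucleophile. Alkyne 14 is deprotonated (n-BuLi, THF, −78 °C) to the lithium acetylide F4, which adds axially, anti to the axial C4 arm, to give the propargylic alcohol F5. NaAlH2(OCH2CH2OMe)2 in THF (0 °C to rt) then reduces F5 by hydroxyl-directed trans-hydroalumination to the E-allylic alcohol, and the route is rejoined at 18.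

**Further compounds**

F1 | step 13 | C9 trimethylsilyl ether of 18 | C[Si](C)(C)O[C@@]1(/C=C/CC(OCC)OCC)C(C)=C[C@H](O[Si](C)(C)C(C)(C)C)C[C@@]1(C)/C=C/OCc2ccc(OC)cc2
F2 | step 13 | trimethylsilyl dienol ether of 21 (C8=C9, C7 and C10 trans) | [C@@H]1(OCc2ccc(OC)cc2)/C=C(\C)C[C@@H](O[Si](C)(C)C(C)(C)C)/C=C(/C)\C(O[Si](C)(C)C)=C\[C@H]1CC(OCC)OCC
F3 | step 14 | C9 epimer of 22, (9R)-alcohol | [C@@H]1(OCc2ccc(OC)cc2)/C=C(\C)C[C@@H](O[Si](C)(C)C(C)(C)C)/C=C(/C)[C@H](O)C[C@H]1CC(OCC)OCC
F4 | step 12 | lithium 4,4-diethoxybut-1-yn-1-ide | [Li]C#CCC(OCC)OCC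
F5 | step 12 | propargylic alcohol: 18 with C7≡C8 in place of the E alkene | O[C@@]1(C#CCC(OCC)OCC)C(C)=C[C@H](O[Si](C)(C)C(C)(C)C)C[C@@]1(C)/C=C/OCc2ccc(OC)cc2
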